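**Retrosynthetic overview**
- Feature: the numbering is that of bicyclo[3.3.1]nonane, with ring A = C1-C2-C3-C4-C5-C9 and ring B = C1-C8-C7-C6-C5-C9. The ring B bridge C6(OH)–C7(NH)–C8H2 has the atom pattern and configuration of L-serinal. Its methylene C8 ends on the oxygenated bridgehead C1, which lies between C9=O and a carbon (C2) that can be carried as a second ketone.
- Endgame: silyl and PMB removal, hydroxyl-directed exo epoxidation of C2=C3 and N-acylation with (E)-7-oxododec-2-enoic acid lead back to the allylic alcohol (C2=C3, C4-OH). That alcohol comes from the 2,9-dione by dehydrogenation, exo epoxidation and Wharton transposition.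
- Key disconnection C1–C8: ring B is closed by intramolecular C-alkylation of the enolate of a ring A 2-(PMB-oxy)-1,3-dione with the primary C8 iodide.
- Disconnection C5–C6: a syn-selective, Felkin–Anh aldol joins the titanium enolate of the dione ethyl enol ether to the protected serinal. C5 has to be set here, because the dione monoanion of the key step cannot epimerise.
- Ring order: ring A is bought (cyclohexane-1,3-dione, C1 oxygen by diazo transfer and O–H insertion), ring B forms in step 9 and the oxirane in step 19.

Key step: step 9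

Remark: the locants C1–C9 of the final bicycle are used for all intermediates. "Exo" means the face of one six-membered ring that is turned away from the other ring.
Assumption: 13 is drawn as one enol tautomer. Every tautomer gives the same delocalised enolate 14.

**Step 1**
Reactants: 1 cyclohexane-1,3-dione
Product: 2 2-diazocyclohexane-1,3-dione
Conditions: p-ABSA, Et3N, MeCN, 0 °C → rt
Reagents that add atoms: 4-acetamidobenzenesulfonyl azide (p-ABSA) CC(=O)Nc1ccc(cc1)S(=O)(=O)N=[N+]=[N-]
Why: Regitz diazo transfer, in which the acidic methylene between the two carbonyls is deprotonated by the amine and takes over N2 from the sulfonyl azide.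

**Step 2**
Reactants: 2 2-diazocyclohexane-1,3-dione, 3 4-methoxybenzyl alcohol
Product: 4 3-hydroxy-2-[(4-methoxybenzyl)oxy]cyclohex-2-en-1-one (enol form of the 2-(PMB-oxy)-1,3-dione)
Conditions: Rh2(OAc)4 (1 mol %), 3 (1.5 equiv), 1,2-dichloroethane, 80 °C, slow addition of 2
Reagents that add atoms: none
Why: Rhodium carbenoid O–H insertion is a known reaction of 2-diazo-1,3-diones with alcohols, it is faster than attack on the anisyl ring, and it installs the future C1 oxygen already protected.

**Step 3**
Reactants: 4 3-hydroxy-2-[(4-methoxybenzyl)oxy]cyclohex-2-en-1-one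
Product: 5 3-ethoxy-2-[(4-methoxybenzyl)oxy]cyclohex-2-en-1-one
Conditions: HC(OEt)3, p-TsOH·H2O (5 mol %), EtOH, rt
Reagents that add atoms: triethyl orthoformate CCOC(OCC)OCC
Why: Acid-catalysed enol etherification with the orthoformate as water scavenger runs at room temperature, where the PMB ether is stable, and the symmetry of 4 allows only one vinylogous ester.

**Step 4**
Reactants: 5 3-ethoxy-2-[(4-methoxybenzyl)oxy]cyclohex-2-en-1-one, 6 N-Boc-N,O-isopropylidene-L-serinal (tert-butyl (4S)-4-formyl-2,2-dimethyl-1,3-oxazolidine-3-carboxylate)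
Product: 9 tert-butyl (4S)-4-{(R)-[(1R)-4-ethoxy-3-(4-methoxybenzyloxy)-2-oxocyclohex-3-en-1-yl](hydroxy)methyl}-2,2-dimethyl-1,3-oxazolidine-3-carboxylate (5R,6R,7S), via lithium dienolate 7 (not isolated), via titanium dienolate 8 (not isolated)
Conditions: LDA, THF, −78 °C; ClTi(OiPr)3, −78 → −40 °C; 6, −78 °C; aq NH4Cl
Reagents that add atoms: none
Why: Kinetic α′-deprotonation of the vinylogous ester and transmetalation give a weakly Lewis acidic alkoxytitanium enolate, whose aldol additions are known to favour syn adducts even from ring-locked enolates and to avoid chelation, so C5/C6 should come out syn (C4 and O6 are trans on ring B) and C6/C7 anti by Felkin–Anh attack (O6 and N7 are cis on ring B), with minor epimers removed by chromatography at this stage.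

**Step 5**
Reactants: 9 aldol adduct
Product: 10 C6 O-TBS ether of 9 (5R,6R,7S)
Conditions: TBSOTf, 2,6-lutidine, CH2Cl2, −78 → 0 °C
Reagents that add atoms: tert-butyldimethylsilyl triflate CC(C)(C)[Si](C)(C)OS(=O)(=O)C(F)(F)F
Why: Silyl triflate silylation is fast enough for the hindered carbinol at low temperature, blocks retro-aldol cleavage, and is too weakly basic to touch C5.

**Step 6**
Reactants: 10 silyl ether
Product: 11 ring A vinylogous ester bearing at C5 the arm C6H(OTBS)-C7H(NHBoc)-C8H2OH (5R,6R,7S)
Conditions: BiBr3 (10 mol %), H2O (2 equiv), MeCN, rt, short time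
Reagents that add atoms: none
Why: Lewis-acid-catalysed hydrolysis of the N,O-aminal, the most acid-labile group present, is known to spare Boc and silyl ethers, and the short contact time keeps the freed C8 hydroxyl from exchanging into the vinylogous ester at C9.

**Step 7**
Reactants: 11 amino alcohol
Product: 12 ring A vinylogous ester bearing at C5 the arm C6H(OTBS)-C7H(NHBoc)-C8H2I (5R,6R,7R; the C7 descriptor changes only through the priority of iodine)
Conditions: I2, PPh3, imidazole, CH2Cl2, 0 °C → rt
Reagents that add atoms: iodine II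
Why: Appel-type iodination proceeds by SN2 displacement at the primary carbon under buffered conditions, is well known for N-Boc 2-amino alcohols, and touches no stereocentre.

**Step 8**
Reactants: 12 iodide
Product: 13 ring A 2-(PMB-oxy)-1,3-dione (enol form) bearing at C5 the arm C6H(OTBS)-C7H(NHBoc)-C8H2I (5R,6R,7R)
Conditions: 1 M aq HCl, THF, 0 °C → rt
Reagents that add atoms: water O
Why: Acid hydrolysis of a vinylogous ester (water adds at C2, ethanol leaves) needs only dilute acid, which the carbamate, the hindered secondary silyl ether, the PMB ether and the alkyl iodide should tolerate.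

**Step 9**
Reactants: 13 iodo dione
Product: 15 (1S,5R,6R,7S)-7-(Boc-amino)-6-(TBS-oxy)-1-(PMB-oxy)bicyclo[3.3.1]nonane-2,9-dione (C6-O exo axial and C7-N exo equatorial), via cesium enolate 14 (not isolated)
Conditions: Cs2CO3 (1.2 equiv), t-BuOH (5 mM), 45 °C, dark
Reagents that add atoms: none
Why: Proposed new method: Cs2CO3 takes only the acidic enol proton of 13, and C1 of the delocalised enolate 14 displaces iodide from the primary carbon C8 in an intramolecular SN2 reaction that forms C1–C8; the carbamate N–H stays protonated, which matters because an N-Boc aziridine would have to be opened at C8 in an unfavourable endo sense. The closest known reaction type is the intramolecular C-alkylation (and the related halonium-induced carbocyclisation) of 2-alkylcyclohexane-1,3-diones to bicyclo[3.3.1]nonane-2,9-diones; a 2-alkoxy donor has not been used, but the oxygen substituent adds little bulk and raises the electron density at C1. Ring B closes in the 6-(enolendo)-exo-tet mode, which is allowed and needs the C5 arm pseudo-axial so that C8 lies over the π face at C1, a conformer already favoured by allylic strain between an equatorial arm and the C9 oxygen. C1 can be reached only from the face that carries the arm, so its S configuration is dictated by C5, which was set in step 4 and cannot epimerise here because the monoanion resists a second deprotonation (the same fact suppresses β-elimination of the C6 silyloxy group); with 5R the chair of ring B places C7-NHBoc equatorial and C6-OTBS axial, both exo. The selectivity needed is carbon over oxygen, since O9 could close a fused dihydropyran by a 6-exo-tet path. It is sought through the soft iodide, the hydrogen-bond-donor solvent that ties up the enolate oxygens, high dilution and the axial bias of the arm, with cesium serving only as the cation of a mild base.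

**Step 10**
Reactants: 15 bicyclic 2,9-dione
Product: 16 C2 trimethylsilyl enol ether of 15 (C2=C3)
Conditions: LiHMDS (2.3 equiv), TMSCl, THF, −78 → 0 °C; cold aq NaHCO3
Reagents that add atoms: chlorotrimethylsilane C[Si](C)(C)Cl
Why: Kinetic enolate silylation can occur only at C3, because C1 is quaternary and a C5 enolate would be a bridgehead alkene, while the extra base covers the carbamate N–H, whose silyl group falls off on work-up.

**Step 11**
Reactants: 16 silyl enol ether
Product: 17 7-(Boc-amino)-6-(TBS-oxy)-1-(PMB-oxy)bicyclo[3.3.1]non-3-ene-2,9-dione (enone C2=O/C3=C4)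
Conditions: Pd(OAc)2 (1.1 equiv), MeCN, rt
Reagents that add atoms: none
Why: In the Saegusa–Ito oxidation divalent palladium binds C3 on the open exo face and syn β-hydride elimination of the exo hydrogen at C4 gives the enone and zerovalent palladium.

**Step 12**
Reactants: 17 enone
Product: 18 exo-3,4-epoxy-7-(Boc-amino)-6-(TBS-oxy)-1-(PMB-oxy)bicyclo[3.3.1]nonane-2,9-dione (oxirane oxygen on the face of ring A away from ring B)
Conditions: t-BuOOH (decane), DBU, CH2Cl2, 0 °C → rt
Reagents that add atoms: tert-butyl hydroperoxide CC(C)(C)OO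
Why: In this Weitz–Scheffer nucleophilic epoxidation the bulky peroxide anion adds to C4 from the convex exo face, because ring B blocks the endo face, which sets C4, and the non-aqueous medium limits attack on the non-enolisable 1,3-dione.

**Step 13**
Reactants: 18 epoxy ketone
Product: 20 7-(Boc-amino)-4-exo-hydroxy-6-(TBS-oxy)-1-(PMB-oxy)bicyclo[3.3.1]non-2-en-9-one, via C2 hydrazone 19 (not isolated)
Conditions: N2H4·H2O (1.5 equiv), AcOH (cat.), MeOH, 0 °C → rt
Reagents that add atoms: none
Why: In the Wharton transposition hydrazine should condense at the activated, exo-accessible C2 ketone rather than at C9 (screened by the axial C6-OTBS on one face and the oxirane oxygen on the other), and loss of N2 opens the epoxide to C2=C3 with the C4–O bond and its exo configuration retained.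

**Step 14**
Reactants: 21 hex-5-enoic acid
Product: 23 N-methoxy-N-methylhex-5-enamide, via acyl imidazole 22 (not isolated)
Conditions: CDI, CH2Cl2, rt; MeNH(OMe)·HCl, rt
Reagents that add atoms: N,O-dimethylhydroxylamine hydrochloride CNOC.Cl
Why: Carbonyldiimidazole activation followed by aminolysis is a standard amide formation and leaves the terminal alkene untouched.

**Step 15**
Reactants: 23 N-methoxy-N-methylhex-5-enamide, 24 pentylmagnesium bromide
Product: 25 undec-1-en-6-one
Conditions: THF, 0 °C; 1 M aq HCl
Reagents that add atoms: none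
Why: In the Weinreb ketone synthesis the chelated tetrahedral intermediate survives until the quench, so no second Grignard addition occurs.

**Step 16**
Reactants: 25 undec-1-en-6-one, 26 acrylic acid
Product: 27 (E)-7-oxododec-2-enoic acid
Conditions: second-generation Hoveyda–Grubbs catalyst (3 mol %), 26 (3 equiv), CH2Cl2, 40 °C
Reagents that add atoms: none
Why: Olefin cross metathesis of a terminal alkene with an electron-poor acrylate partner is selective for the cross product and sets the E alkene under thermodynamic control.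

**Step 17**
Reactants: 20 allylic alcohol
Product: 29 7-amino-4-exo-hydroxy-6-(TBS-oxy)-1-(PMB-oxy)bicyclo[3.3.1]non-2-en-9-one, via silyl carbamate silyl ether 28 (not isolated)
Conditions: TMSOTf, 2,6-lutidine, CH2Cl2, 0 °C; MeOH, rt
Reagents that add atoms: none
Why: Silyl-triflate-mediated Boc cleavage (tert-butyl lost as isobutene, silyl carbamate and C4 silyl ether removed by methanol) works under buffered aprotic conditions that should spare the PMB ether, the TBS ether and the allylic alcohol.

**Step 18**
Reactants: 29 amine, 27 (E)-7-oxododec-2-enoic acid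
Product: 30 (E)-7-oxododec-2-enamide of 29
Conditions: DIC, HOBt, CH2Cl2/DMF, 0 °C → rt
Reagents that add atoms: none
Why: In this carbodiimide amide coupling through the benzotriazolyl ester the equatorial primary amine is far more nucleophilic than the C4 hydroxyl.

**Step 19**
Reactants: 30 amide
Product: 31 exo-2,3-epoxide of 30 (oxirane oxygen syn to C4-OH)
Conditions: VO(acac)2 (5 mol %), t-BuOOH (decane), CH2Cl2, 0 °C → rt
Reagents that add atoms: tert-butyl hydroperoxide CC(C)(C)OO
Why: In the hydroxyl-directed vanadium-catalysed epoxidation the pseudo-axial exo C4-OH delivers the peroxide to its own face, which is also the convex face, setting C2 and C3, while the electron-poor enamide alkene is not attacked.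

**Step 20**
Reactants: 31 epoxide
Product: 32 6-O-TBS derivative of the target (free C1 carbinol)
Conditions: DDQ, CH2Cl2/pH 7 buffer, 0 °C → rt
Reagents that add atoms: none
Why: Oxidative PMB cleavage by hydride abstraction from the anisylic carbon and hydrolysis of the oxocarbenium ion is neutral and leaves the epoxide, silyl ether, ketones and enamide intact.

**Step 21**
Reactants: 32 6-O-TBS derivative of the target
Product: 33 target
Conditions: HF·pyridine, pyridine, THF, 0 °C → rt
Reagents that add atoms: none
Why: Fluoride desilylation in a pyridine-buffered medium avoids the base that could trigger an α-ketol shift, and the hydroxyls at C1 and C4 lie syn to the oxirane oxygen, so no Payne migration can occur.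

**Compound list**
1 | cyclohexane-1,3-dione | O=C1CCCC(=O)C1 | starting material
2 | 2-diazocyclohexane-1,3-dione | [N-]=[N+]=C1C(=O)CCCC1=O | intermediate
3 | 4-methoxybenzyl alcohol | COc1ccc(CO)cc1 | starting material
4 | 3-hydroxy-2-[(4-methoxybenzyl)oxy]cyclohex-2-en-1-one | O=C1CCCC(O)=C1OCc2ccc(OC)cc2 | intermediate
5 | 3-ethoxy-2-[(4-methoxybenzyl)oxy]cyclohex-2-en-1-one | CCOC1=C(OCc2ccc(OC)cc2)C(=O)CCC1 | intermediate
6 | N-Boc-N,O-isopropylidene-L-serinal | CC1(C)OC[C@@H](C=O)N1C(=O)OC(C)(C)C | starting material
7 | lithium dienolate of 5 | [Li+].CCOC1=C(OCc2ccc(OC)cc2)C([O-])=CCC1 | intermediate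
8 | triisopropoxytitanium dienolate of 5 | CCOC1=C(OCc2ccc(OC)cc2)C(O[Ti](OC(C)C)(OC(C)C)OC(C)C)=CCC1 | intermediate
9 | aldol adduct (5R,6R,7S) | CC(C)(C)OC(=O)N1[C@@H](COC1(C)C)[C@H](O)[C@H]2CCC(OCC)=C(OCc3ccc(OC)cc3)C2=O | intermediate
10 | C6 O-TBS ether of 9 | CC(C)(C)OC(=O)N1[C@@H](COC1(C)C)[C@H](O[Si](C)(C)C(C)(C)C)[C@H]2CCC(OCC)=C(OCc3ccc(OC)cc3)C2=O | intermediate
11 | N-Boc amino alcohol (C8-OH) | CC(C)(C)OC(=O)N[C@@H](CO)[C@H](O[Si](C)(C)C(C)(C)C)[C@H]1CCC(OCC)=C(OCc2ccc(OC)cc2)C1=O | intermediate
12 | C8 iodide, ethyl enol ether | CC(C)(C)OC(=O)N[C@@H](CI)[C@H](O[Si](C)(C)C(C)(C)C)[C@H]1CCC(OCC)=C(OCc2ccc(OC)cc2)C1=O | intermediate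
13 | C8 iodide, 2-(PMB-oxy)-1,3-dione (enol form), key-step precursor | CC(C)(C)OC(=O)N[C@@H](CI)[C@H](O[Si](C)(C)C(C)(C)C)[C@H]1CCC(O)=C(OCc2ccc(OC)cc2)C1=O | intermediate
14 | cesium enolate of 13 | [Cs+].CC(C)(C)OC(=O)N[C@@H](CI)[C@H](O[Si](C)(C)C(C)(C)C)[C@H]1CCC([O-])=C(OCc2ccc(OC)cc2)C1=O | intermediate
15 | (1S,5R,6R,7S)-bicyclo[3.3.1]nonane-2,9-dione, key-step product | CC(C)(C)OC(=O)N[C@H]1C[C@@]2(OCc3ccc(OC)cc3)C(=O)[C@H](CCC2=O)[C@H]1O[Si](C)(C)C(C)(C)C | intermediate
16 | C2 TMS enol ether | CC(C)(C)OC(=O)N[C@H]1C[C@@]2(OCc3ccc(OC)cc3)C(=O)[C@H](CC=C2O[Si](C)(C)C)[C@H]1O[Si](C)(C)C(C)(C)C | intermediate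
17 | C3=C4 enone | CC(C)(C)OC(=O)N[C@H]1C[C@@]2(OCc3ccc(OC)cc3)C(=O)[C@H](C=CC2=O)[C@H]1O[Si](C)(C)C(C)(C)C | intermediate
18 | exo-3,4-epoxy ketone | CC(C)(C)OC(=O)N[C@H]1C[C@@]2(OCc3ccc(OC)cc3)C(=O)[C@H]([C@@H]4O[C@@H]4C2=O)[C@H]1O[Si](C)(C)C(C)(C)C | intermediate
19 | C2 hydrazone of 18 | CC(C)(C)OC(=O)N[C@H]1C[C@@]2(OCc3ccc(OC)cc3)C(=O)[C@H]([C@@H]4O[C@@H]4C2=NN)[C@H]1O[Si](C)(C)C(C)(C)C | intermediate
20 | allylic alcohol (C2=C3, 4-exo-OH) | CC(C)(C)OC(=O)N[C@H]1C[C@@]2(OCc3ccc(OC)cc3)C(=O)[C@H]([C@H](O)C=C2)[C@H]1O[Si](C)(C)C(C)(C)C | intermediate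
21 | hex-5-enoic acid | C=CCCCC(=O)O | starting material
22 | 1-(hex-5-enoyl)imidazole | C=CCCCC(=O)n1ccnc1 | intermediate
23 | N-methoxy-N-methylhex-5-enamide | C=CCCCC(=O)N(C)OC | intermediate
24 | pentylmagnesium bromide | CCCCC[Mg]Br | starting material
25 | undec-1-en-6-one | C=CCCCC(=O)CCCCC | intermediate
26 | acrylic acid | C=CC(=O)O | starting material
27 | (E)-7-oxododec-2-enoic acid | CCCCCC(=O)CCC/C=C/C(=O)O | intermediate
28 | N-(trimethylsilyloxycarbonyl) C4-O-TMS derivative | C[Si](C)(C)OC(=O)N[C@H]1C[C@@]2(OCc3ccc(OC)cc3)C(=O)[C@H]([C@H](O[Si](C)(C)C)C=C2)[C@H]1O[Si](C)(C)C(C)(C)C | intermediate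
29 | C7 primary amine | N[C@H]1C[C@@]2(OCc3ccc(OC)cc3)C(=O)[C@H]([C@H](O)C=C2)[C@H]1O[Si](C)(C)C(C)(C)C | intermediate
30 | (E)-7-oxododec-2-enamide of 29 | CCCCCC(=O)CCC/C=C/C(=O)N[C@H]1C[C@@]2(OCc3ccc(OC)cc3)C(=O)[C@H]([C@H](O)C=C2)[C@H]1O[Si](C)(C)C(C)(C)C | intermediate
31 | exo-2,3-epoxide of 30 | CCCCCC(=O)CCC/C=C/C(=O)N[C@H]1C[C@@]2(OCc3ccc(OC)cc3)C(=O)[C@H]([C@H](O)[C@@H]4O[C@@H]42)[C@H]1O[Si](C)(C)C(C)(C)C | intermediate
32 | 6-O-TBS derivative of the target | CCCCCC(=O)CCC/C=C/C(=O)N[C@H]1C[C@@]2(O)C(=O)[C@H]([C@H](O)[C@@H]3O[C@@H]32)[C@H]1O[Si](C)(C)C(C)(C)C | intermediate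
33 | target, (1S,2S,3S,4S,5S,6R,7S) in the numbering used here | CCCCCC(=O)CCC/C=C/C(=O)N[C@H]1C[C@@]2(O)C(=O)[C@H]([C@H](O)[C@@H]3O[C@@H]32)[C@H]1O | target

**Step count**
Total step count: 21. Longest linear sequence: 18 (steps 1–13 and 17–21).

**Steps most likely to fail**

**Step 9.** The enolate may alkylate on the C9 oxygen and close a fused dihydropyran instead of ring B. The closure may also be slow enough for the carbamate to attack the iodide. The fallback changes the nucleophile from an oxygen enolate to an aza-enolate. It relies on the known behaviour of mono-N,N-dimethylhydrazones of 2-substituted cyclohexane-1,3-diones, which are alkylated at carbon by unactivated primary iodides where the parent diones react on oxygen. It sets out from 11.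
- Exchange of the ethoxy group with Me2NNH2 (EtOH, 50 °C) gives the vinylogous hydrazide alcohol F1.
- Iodination as in step 7 gives the vinylogous hydrazide iodide F2.
- KH (1 equiv, THF, 0 °C → rt) closes C1–C8 to the bicyclic C2 dimethylhydrazone F3.
- Cu(OAc)2 in aqueous THF hydrolyses the hydrazone, and the route is rejoined at 15.

**Step 4.** Simple diastereoselection at C5 may be poor (the chair-type anti pathway may take over), the Felkin–Anh facial selectivity may erode, or the adduct may undergo retro-aldol cleavage on work-up. The fallback replaces the closed, metal-centred transition state by an open, metal-free one, which is known to favour syn adducts whatever the enolate geometry. It sets out from 5.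
- LDA and TMSCl (THF, −78 °C) give the isolated trimethylsilyl dienol ether F4.
- F4 reacts with 6 under catalysis by tris(dimethylamino)sulfonium difluorotrimethylsilicate (THF, −78 °C) to give the O-trimethylsilyl aldol adduct F5.
- Citric acid in MeOH removes the silyl group, and the route is rejoined at 9.

**Step 13.** Hydrazine may condense at the C9 ketone or cleave the non-enolisable 1,3-dione by retro-Claisen attack. The fallback avoids nucleophiles at carbonyl carbon and uses the fact that only C2 can enolise. It sets out from 15 and bypasses steps 10–13.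
- LiHMDS and N-(5-chloro-2-pyridyl)triflimide (THF, −78 °C) give the C2 enol triflate F6.
- Reduction with Pd(OAc)2, PPh3, HCO2H and Et3N (DMF, 50 °C) gives the C2=C3 alkene F7.
- Allylic hydroxylation with SeO2 and t-BuOOH (CH2Cl2, rt) runs by an ene reaction on the exo face followed by a [2,3] shift. C4 is the only allylic carbon that bears hydrogen, so the hydroxyl is placed exo at C4, and the route is rejoined at 20.

**Further compounds**
F1 | step 9 | vinylogous hydrazide alcohol | CC(C)(C)OC(=O)N[C@@H](CO)[C@H](O[Si](C)(C)C(C)(C)C)[C@H]1CCC(NN(C)C)=C(OCc2ccc(OC)cc2)C1=O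
F2 | step 9 | vinylogous hydrazide iodide | CC(C)(C)OC(=O)N[C@@H](CI)[C@H](O[Si](C)(C)C(C)(C)C)[C@H]1CCC(NN(C)C)=C(OCc2ccc(OC)cc2)C1=O
F3 | step 9 | bicyclic C2 dimethylhydrazone | CC(C)(C)OC(=O)N[C@H]1C[C@@]2(OCc3ccc(OC)cc3)C(=O)[C@H](CCC2=NN(C)C)[C@H]1O[Si](C)(C)C(C)(C)C
F4 | step 4 | trimethylsilyl dienol ether of 5 | CCOC1=C(OCc2ccc(OC)cc2)C(O[Si](C)(C)C)=CCC1
F5 | step 4 | O-trimethylsilyl aldol adduct | CC(C)(C)OC(=O)N1[C@@H](COC1(C)C)[C@H](O[Si](C)(C)C)[C@H]2CCC(OCC)=C(OCc3ccc(OC)cc3)C2=O
F6 | step 13 | C2 enol triflate | CC(C)(C)OC(=O)N[C@H]1C[C@@]2(OCc3ccc(OC)cc3)C(=O)[C@H](CC=C2OS(=O)(=O)C(F)(F)F)[C@H]1O[Si](C)(C)C(C)(C)C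
F7 | step 13 | C2=C3 alkene | CC(C)(C)OC(=O)N[C@H]1C[C@@]2(OCc3ccc(OC)cc3)C(=O)[C@H](CC=C2)[C@H]1O[Si](C)(C)C(C)(C)C
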